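## Retrosynthetic overview

1. The target is taken back to its 7-O-TBS / 2'-O-MOM protected form; the pyran ring is opened at O1–C2 (Mitsunobu) to a formyl diol.
2. The 8-CHO is installed at the diol stage, where the only free phenol (future O1) has a single open ortho position, C8.
3. The diol comes from reduction of a (3R)-3-aryl-3,4-dihydrocoumarin.
4. Key disconnection, C3–C1': a racemic 3-bromodihydrocoumarin (α-carbonyl cation / enolonium equivalent, ring A) is joined to a ring B arylzinc by stereoconvergent nickel catalysis, which sets C3.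
5. Ring order: the ring A lactone is formed first (5-methoxyresorcinol + acrylic acid), ring B is built by two directed metalations of 3-methoxyphenol, and the chroman ring is closed late.

Assumption: C3 of the target is R by CIP analysis of the given SMILES; in step 5 the (S,S)-ligand is taken to give the 3R lactone, and if the sense of induction proves opposite the commercially available (R,R)-ligand is used instead.

## Route

Step 1
Reactants: 1 5-methoxyresorcinol; 2 acrylic acid
Product: 3 7-hydroxy-5-methoxychroman-2-one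
Conditions: 2 (1.2 equiv), CF3SO3H (10 mol %), toluene, 90 °C
Reagents that add atoms: none
Why: Acid-catalysed Friedel–Crafts hydroarylation of the acrylate followed by lactonisation (dihydrocoumarin annulation); attack at the two equivalent positions para to one OH and ortho to the other gives the 7-hydroxy-5-methoxy isomer as the expected major product, and the minor 5-hydroxy-7-methoxy isomer is removed by chromatography.

Step 2
Reactants: 3 7-hydroxy-5-methoxychroman-2-one
Product: 5 rac-3-bromo-7-(tert-butyldimethylsilyloxy)-5-methoxychroman-2-one, via bis-silyl ketene acetal 4 (not isolated)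
Conditions: TBSOTf (2.3 equiv), Et3N (3 equiv), CH2Cl2, 0 °C → rt; then NBS (1.05 equiv), THF, −78 °C, cold quench
Reagents that add atoms: TBSOTf (tert-butyldimethylsilyl triflate), CC(C)(C)[Si](C)(C)OS(=O)(=O)C(F)(F)F; NBS (N-bromosuccinimide), O=C1CCC(=O)N1Br
Why: Soft enolisation of the acidic aryl lactone gives the O-silyl ketene acetal while the phenol is silylated in the same pot, and electrophilic bromination of the ketene acetal installs the α-bromide; the new centre is racemic, which does not matter because step 5 is stereoconvergent.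

Step 3
Reactants: 6 3-methoxyphenol
Product: 7 1-methoxy-3-(methoxymethoxy)benzene
Conditions: MOMCl, i-Pr2NEt, CH2Cl2, 0 °C → rt
Reagents that add atoms: MOMCl (chloromethyl methyl ether), COCCl
Why: Williamson-type O-alkylation of the phenol; the MOM ether serves as protecting group and as ortho-directing group for both later metalations.

Step 4
Reactants: 7 1-methoxy-3-(methoxymethoxy)benzene; 8 prenyl bromide
Product: 10 1-methoxy-3-(methoxymethoxy)-2-(3-methylbut-2-en-1-yl)benzene, via aryllithium 9 (not isolated)
Conditions: n-BuLi, THF, 0 °C, 1 h; then 8, −78 °C → rt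
Reagents that add atoms: none
Why: Directed ortho-metalation at the position flanked by OMOM and OMe, then SN2 alkylation of the aryllithium by the allylic bromide.

Step 5
Reactants: 10 1-methoxy-3-(methoxymethoxy)-2-(3-methylbut-2-en-1-yl)benzene; 5 rac-3-bromo-7-(tert-butyldimethylsilyloxy)-5-methoxychroman-2-one
Product: 13 (3R)-7-(tert-butyldimethylsilyloxy)-5-methoxy-3-[4-methoxy-2-(methoxymethoxy)-3-(3-methylbut-2-en-1-yl)phenyl]chroman-2-one, via aryllithium 11 (not isolated), via arylzinc iodide 12 (not isolated)
Conditions: 10 (1.6 equiv), n-BuLi, THF, 0 °C, 2 h; ZnI2, THF, 0 °C → rt; then 5 (1.0 equiv), NiCl2·glyme (10 mol %), (S,S)-i-Pr-pybox [2,6-bis((4S)-4-isopropyl-4,5-dihydrooxazol-2-yl)pyridine] (13 mol %), glyme/THF, −30 °C; pH 7 work-up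
Reagents that add atoms: none
Why: Proposed new method: the α-bromolactone serves as an α-carbonyl cation (enolonium) equivalent, since a low-valent nickel–pybox complex abstracts bromine from either enantiomer of 5 to give a planar α-lactone radical that is captured by the chiral aryl–nickel species formed from 12 and reductively eliminated to one enantiomer, so the C3 stereocentre is set by the ligand under non-basic conditions at −30 °C where the α-aryl lactone should not racemise (OMOM-directed lithiation of 10 supplies the nucleophile); the closest known reaction types are the nickel/pybox-catalysed stereoconvergent Negishi α-arylation of racemic α-bromoketones with ArZnI and the nickel-catalysed stereoconvergent Hiyama arylation of racemic α-bromo aryl esters.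

Step 6
Reactants: 13 (3R)-7-(tert-butyldimethylsilyloxy)-5-methoxy-3-[4-methoxy-2-(methoxymethoxy)-3-(3-methylbut-2-en-1-yl)phenyl]chroman-2-one
Product: 14 (2R)-3-[4-(tert-butyldimethylsilyloxy)-2-hydroxy-6-methoxyphenyl]-2-[4-methoxy-2-(methoxymethoxy)-3-(3-methylbut-2-en-1-yl)phenyl]propan-1-ol
Conditions: LiBH4 (2.5 equiv), THF, 0 °C → rt
Reagents that add atoms: none
Why: Borohydride reduction of the activated aryl-ester lactone to the phenol/primary-alcohol diol; the weakly basic hydride reduces faster than it enolises, so C3 keeps its configuration and afterwards is no longer acidic.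

Step 7
Reactants: 14 (2R)-3-[4-(tert-butyldimethylsilyloxy)-2-hydroxy-6-methoxyphenyl]-2-[4-methoxy-2-(methoxymethoxy)-3-(3-methylbut-2-en-1-yl)phenyl]propan-1-ol
Product: 15 6-(tert-butyldimethylsilyloxy)-2-hydroxy-3-{(2R)-3-hydroxy-2-[4-methoxy-2-(methoxymethoxy)-3-(3-methylbut-2-en-1-yl)phenyl]propyl}-4-methoxybenzaldehyde
Conditions: MgCl2 (3 equiv), Et3N (6 equiv), (CH2O)n (6 equiv), THF, 65 °C
Reagents that add atoms: paraformaldehyde (as formaldehyde), C=O
Why: Magnesium-phenoxide-directed ortho-formylation (Casnati–Skattebøl type) is strictly ortho to a free phenol; the only free phenol has one open ortho position (future C8), so the aldehyde is placed regiospecifically while the silylated and MOM-protected oxygens cannot direct.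

Step 8
Reactants: 15 6-(tert-butyldimethylsilyloxy)-2-hydroxy-3-{(2R)-3-hydroxy-2-[4-methoxy-2-(methoxymethoxy)-3-(3-methylbut-2-en-1-yl)phenyl]propyl}-4-methoxybenzaldehyde
Product: 16 (3R)-7-(tert-butyldimethylsilyloxy)-5-methoxy-3-[4-methoxy-2-(methoxymethoxy)-3-(3-methylbut-2-en-1-yl)phenyl]chroman-8-carbaldehyde
Conditions: PPh3 (1.5 equiv), DIAD (1.5 equiv), THF (0.02 M), 0 °C → rt
Reagents that add atoms: none
Why: Intramolecular Mitsunobu etherification (6-exo) of the acidic salicylaldehyde-type phenol with the primary alcohol closes the chroman ring; C3 is not a reacting centre and stays R, and the masked ring B oxygen cannot close a dihydrobenzofuran.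

Step 9
Reactants: 16 (3R)-7-(tert-butyldimethylsilyloxy)-5-methoxy-3-[4-methoxy-2-(methoxymethoxy)-3-(3-methylbut-2-en-1-yl)phenyl]chroman-8-carbaldehyde
Product: 17 (3R)-7-hydroxy-3-[2-hydroxy-4-methoxy-3-(3-methylbut-2-en-1-yl)phenyl]-5-methoxychroman-8-carbaldehyde
Conditions: HCl (1.25 M in MeOH), 40 °C; aqueous work-up
Reagents that add atoms: none
Why: Acid-catalysed acetal exchange removes the MOM ether and acidic methanolysis cleaves the aryl silyl ether in one operation, under conditions mild enough that the ortho-prenylphenol should not cyclise to a dimethylchroman.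

## Compound list

1 | 5-methoxyresorcinol (5-methoxybenzene-1,3-diol) | COc1cc(O)cc(O)c1 | starting material
2 | acrylic acid | C=CC(=O)O | starting material
3 | 7-hydroxy-5-methoxychroman-2-one | COc1cc(O)cc2OC(=O)CCc12 | intermediate
4 | 2,7-bis(tert-butyldimethylsilyloxy)-5-methoxy-4H-chromene (bis-silyl ketene acetal, not isolated) | COc1cc(O[Si](C)(C)C(C)(C)C)cc2OC(O[Si](C)(C)C(C)(C)C)=CCc12 | intermediate
5 | rac-3-bromo-7-(tert-butyldimethylsilyloxy)-5-methoxychroman-2-one | COc1cc(O[Si](C)(C)C(C)(C)C)cc2OC(=O)C(Br)Cc12 | intermediate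
6 | 3-methoxyphenol | COc1cccc(O)c1 | starting material
7 | 1-methoxy-3-(methoxymethoxy)benzene | COCOc1cccc(OC)c1 | intermediate
8 | prenyl bromide (1-bromo-3-methylbut-2-ene) | CC(C)=CCBr | starting material
9 | [2-methoxy-6-(methoxymethoxy)phenyl]lithium (not isolated) | [Li]c1c(OC)cccc1OCOC | intermediate
10 | 1-methoxy-3-(methoxymethoxy)-2-(3-methylbut-2-en-1-yl)benzene | COCOc1cccc(OC)c1CC=C(C)C | intermediate
11 | [4-methoxy-2-(methoxymethoxy)-3-(3-methylbut-2-en-1-yl)phenyl]lithium (not isolated) | COCOc1c([Li])ccc(OC)c1CC=C(C)C | intermediate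
12 | [4-methoxy-2-(methoxymethoxy)-3-(3-methylbut-2-en-1-yl)phenyl]zinc iodide (not isolated) | COCOc1c([Zn]I)ccc(OC)c1CC=C(C)C | intermediate
13 | (3R)-7-(tert-butyldimethylsilyloxy)-5-methoxy-3-[4-methoxy-2-(methoxymethoxy)-3-(3-methylbut-2-en-1-yl)phenyl]chroman-2-one | COc1ccc([C@@H]2C(=O)Oc3cc(O[Si](C)(C)C(C)(C)C)cc(OC)c3C2)c(OCOC)c1CC=C(C)C | intermediate
14 | (2R)-3-[4-(tert-butyldimethylsilyloxy)-2-hydroxy-6-methoxyphenyl]-2-[4-methoxy-2-(methoxymethoxy)-3-(3-methylbut-2-en-1-yl)phenyl]propan-1-ol | COc1ccc([C@H](CO)Cc2c(O)cc(O[Si](C)(C)C(C)(C)C)cc2OC)c(OCOC)c1CC=C(C)C | intermediate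
15 | 6-(tert-butyldimethylsilyloxy)-2-hydroxy-3-{(2R)-3-hydroxy-2-[4-methoxy-2-(methoxymethoxy)-3-(3-methylbut-2-en-1-yl)phenyl]propyl}-4-methoxybenzaldehyde | COc1ccc([C@H](CO)Cc2c(O)c(C=O)c(O[Si](C)(C)C(C)(C)C)cc2OC)c(OCOC)c1CC=C(C)C | intermediate
16 | (3R)-7-(tert-butyldimethylsilyloxy)-5-methoxy-3-[4-methoxy-2-(methoxymethoxy)-3-(3-methylbut-2-en-1-yl)phenyl]chroman-8-carbaldehyde | COc1ccc([C@@H]2COc3c(C=O)c(O[Si](C)(C)C(C)(C)C)cc(OC)c3C2)c(OCOC)c1CC=C(C)C | intermediate
17 | (3R)-7-hydroxy-3-[2-hydroxy-4-methoxy-3-(3-methylbut-2-en-1-yl)phenyl]-5-methoxychroman-8-carbaldehyde | COc1ccc([C@@H]2COc3c(C=O)c(O)cc(OC)c3C2)c(O)c1CC=C(C)C | target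

## Step count

Total steps: 9. Longest linear sequence: 7 (steps 1, 2, 5, 6, 7, 8, 9; the ring B branch, steps 3, 4, 5–9, is equally long).

## Three steps most likely to fail

Step 5 (stereoconvergent arylation). The lactone is a new substrate class for this catalysis, the arylzinc is ortho-substituted, HBr loss from 5 to the coumarin competes, and the lithiation of 10 could partly go to the benzylic/allylic CH2. Fallback: set out again from 5 and 10 and run the same arylzinc coupling with an achiral catalyst (NiCl2·glyme, 2,2'-bipyridine, THF/glyme, 0 °C) to give rac-7-(tert-butyldimethylsilyloxy)-5-methoxy-3-[4-methoxy-2-(methoxymethoxy)-3-(3-methylbut-2-en-1-yl)phenyl]chroman-2-one F1. This is converted with LiHMDS and TMSCl (THF, −78 °C) into the ketene acetal 7-(tert-butyldimethylsilyloxy)-5-methoxy-3-[4-methoxy-2-(methoxymethoxy)-3-(3-methylbut-2-en-1-yl)phenyl]-2-(trimethylsilyloxy)-4H-chromene F2. F2 is then protonated enantioselectively with phenol and the chiral Brønsted acid (R)-3,3'-bis(2,4,6-triisopropylphenyl)-1,1'-binaphthyl-2,2'-diyl N-triflylthiophosphoramide (10 mol %, toluene, −78 °C). The key C–C bond is still made from the α-bromolactone, but the stereocentre is set by C–H bond formation; the sequence comes back at 13.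

Step 1 (regiochemistry of the annulation). Attack at the carbon between the two hydroxyls would give the 5-hydroxy-7-methoxy lactone, and the ratio is not known in advance. Fallback: set out from 1 and fix the position of the carbon first by Vilsmeier–Haack formylation (POCl3, DMF, EtOAc, 0 °C → rt; H2O) to 2,4-dihydroxy-6-methoxybenzaldehyde F3, a crystalline aldehyde whose constitution follows directly from its unsymmetrical NMR spectrum. Wittig olefination with Ph3P=CHCO2Et in N,N-diethylaniline at reflux gives ethyl (E)-3-(2,4-dihydroxy-6-methoxyphenyl)acrylate F4, which isomerises and lactonises in the same pot to 7-hydroxy-5-methoxycoumarin F5. Hydrogenation (H2, Pd/C, EtOAc) comes back at 3.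

Step 7 (formylation of the diol). The reacting position lies between the phenol and the bulky silyl ether, the free primary alcohol also binds magnesium, and the silyl ether may be partly lost once the aldehyde is in place. Fallback: set out from 14 and close the ring first (PPh3, DIAD, THF) to (3R)-7-(tert-butyldimethylsilyloxy)-5-methoxy-3-[4-methoxy-2-(methoxymethoxy)-3-(3-methylbut-2-en-1-yl)phenyl]chromane F6. Both protecting groups are removed (HCl in MeOH, 40 °C) to give (3R)-3-[2-hydroxy-4-methoxy-3-(3-methylbut-2-en-1-yl)phenyl]-5-methoxychroman-7-ol F7. Formylation comes last (MgCl2, Et3N, (CH2O)n, MeCN, reflux), now directed by the 7-OH; the ring B phenol has no open ortho position. C8 is expected to be favoured over C6 because the neighbouring 5-OMe turns its methyl group toward C6, but a C6 isomer may need to be separated. This arrives directly at 17.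

## Further compounds

F1 | step 5 | rac-7-(tert-butyldimethylsilyloxy)-5-methoxy-3-[4-methoxy-2-(methoxymethoxy)-3-(3-methylbut-2-en-1-yl)phenyl]chroman-2-one | COc1ccc(C2C(=O)Oc3cc(O[Si](C)(C)C(C)(C)C)cc(OC)c3C2)c(OCOC)c1CC=C(C)C
F2 | step 5 | 7-(tert-butyldimethylsilyloxy)-5-methoxy-3-[4-methoxy-2-(methoxymethoxy)-3-(3-methylbut-2-en-1-yl)phenyl]-2-(trimethylsilyloxy)-4H-chromene | COc1ccc(C2=C(O[Si](C)(C)C)Oc3cc(O[Si](C)(C)C(C)(C)C)cc(OC)c3C2)c(OCOC)c1CC=C(C)C
F3 | step 1 | 2,4-dihydroxy-6-methoxybenzaldehyde | COc1cc(O)cc(O)c1C=O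
F4 | step 1 | ethyl (E)-3-(2,4-dihydroxy-6-methoxyphenyl)acrylate | CCOC(=O)/C=C/c1c(O)cc(O)cc1OC
F5 | step 1 | 7-hydroxy-5-methoxycoumarin | COc1cc(O)cc2OC(=O)C=Cc12
F6 | step 7 | (3R)-7-(tert-butyldimethylsilyloxy)-5-methoxy-3-[4-methoxy-2-(methoxymethoxy)-3-(3-methylbut-2-en-1-yl)phenyl]chromane | COc1ccc([C@@H]2COc3cc(O[Si](C)(C)C(C)(C)C)cc(OC)c3C2)c(OCOC)c1CC=C(C)C
F7 | step 7 | (3R)-3-[2-hydroxy-4-methoxy-3-(3-methylbut-2-en-1-yl)phenyl]-5-methoxychroman-7-ol | COc1ccc([C@@H]2COc3cc(O)cc(OC)c3C2)c(O)c1CC=C(C)C
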